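## Structural features

The target is a (2S)-flavanone: benzo ring A (C4a to C8a) is fused to the dihydropyranone ring C (O1, C2, C3 and the C4 ketone), and ring B, a 4-hydroxy-3-methoxyphenyl group, is attached at C2. Ring A is a phloroglucinol-type ring with hydroxyls at C5 and C7, a 3-methylbut-2-enyl (prenyl) group between them at C6, an unsubstituted C8, and its third oxygen serving as O1. C2 is the only stereocentre; it is benzylic, bears O1 and lies beta to the ketone, so base opens ring C to the 2'-hydroxychalcone (retro-oxa-Michael) and the configuration is lost. The prenyl double bond, flanked by two phenols, cyclises to a dimethylchroman under strong acid and does not survive hydrogenation, which rules out benzyl ethers and an acidic end-game. The real difficulties are two: one isolated stereocentre must be set in the absolute sense with no neighbouring centre to relay from, and it must be decided which of the two ortho oxygens of ring A becomes O1 (6-prenyl versus 8-prenyl). The key step uses the fact that O1–C8a–C4a–C4 is the skeleton of a salicylaldehyde at the aldehyde oxidation level and that C2–C3 with its aryl group is a styrene, so ring C is a formal [4+2] adduct whose C4 is re-oxidised afterwards.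

## Logic of the disconnections

**14 from 13.** The three phenolic O–H bonds of 14 are traced back to O–Si bonds. Silyl ethers are the only phenol protection here that comes off without acid, hydrogen or strong base. 13 has no free phenol, so it cannot open to a chalcone and its prenyl group cannot cyclise. The forward step must release three phenols without ever forming a phenoxide next to the ketone.

**13 from 11 by way of 12.** The C4=O bond is traced back to the C4–OH bond of 12 and then to the C4–OMe bond of 11. The cycloaddition delivers C4 as a benzylic methyl ether, one oxidation level below the ketone. No skeletal bond changes, and the transient C4 centre need not be controlled for its own sake. The forward steps must ionise C4 selectively (not C2) and oxidise under neutral conditions.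

**11 from 7 and 9 by way of 10.** C3–C4 and O1–C2 are cut, which opens ring C. 7 supplies O1–C8a–C4a–C4 as a heterodiene and 9 supplies C2–C3 with ring B. This is the most convergent cut: two achiral fragments of similar size, and both stereocentres are created in one event. The forward step needs catalyst control of the face of a cationic heterodiene, head-to-tail regiochemistry, and preference for the styrene over the prenyl alkene. Two design points serve this. 7 has exactly one free hydroxyl, so only one chroman regioisomer is possible. 7 is not exposed to an alcohol solvent but is converted in the flask into 10 with a stoichiometric methoxy donor, so the ion pair stays tight and the silyl ethers ortho and para to the cationic carbon are not solvolysed.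

**9 from 8.** One O–Si bond is cut. The phenol is masked so that the benzylic cation is a silyloxy-stabilised one and ring B survives the later oxidation. The forward step is a routine silylation.

**7 from 4 by way of 6 and 5.** The bond between the ring carbon (future C6) and the prenyl CH2 is cut, and the prenyl unit is returned to the oxygen that becomes O1. Direct C-prenylation of a free polyphenol gives O-, C- and poly-alkylation mixtures and would still leave the three oxygens to be differentiated. The tandem [3,3] shifts place the prenyl group between the two silyloxy groups and at the same time liberate the single hydroxyl needed for ring closure. The demand is that the second shift outruns enolisation of 5.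

**4 from 2 and 3.** The O–CH2 bond is cut. The forward etherification must be neutral, because carbonate bases cleave or scramble aryl silyl ethers.

**2 from 1.** Two O–Si bonds are cut. 1 is commercial and already carries the formyl group, so no formylation is needed. The forward step relies on the formyl group holding back one ortho hydroxyl by hydrogen bonding, so that two equivalents of silyl chloride stop at the bis-ether.

## Other disconnections considered

**Alternative 1:** Ring A is dismantled: C5–C6, C7–C8 and C4a–C5 are cut and C8–C8a is traced to a migration. This leaves the chiral dihydropyranone A2, which holds O1, C2 with its aryl group, C3, the C4 ketone, C4a and C8a and carries a diazoacetyl group on the future C8a, and the siloxyalkyne A3, which carries the prenyl group. Irradiation of A2 would trigger a Wolff rearrangement to a vinylketene; [2+2] addition of A3, four-electron opening of the cyclobutenone and six-electron closure would give the phenol A1 (5-OH free, prenyl at C6, silyl ether at C7).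
- In its favour: the ring-A pattern is written into A3, so 6- versus 8-prenyl cannot arise (equal to the chosen plan, which settles it through the single free hydroxyl of 7). C4 is a ketone from the start, so no redox adjustment follows (better than the chosen plan). C2 would be set earlier by an asymmetric hetero-Diels–Alder construction of the pyranone, a reaction class with catalytic precedent, whereas the chosen key step has none (better).
- Against it here: ring A is the cheapest part of the molecule and is available intact from 1. Building it requires a diazo ketone, a sensitive ynol silyl ether, and photolysis of a substrate whose enone chromophore and allylic C2–O1 bond can respond to light or to the ketene stage by ring opening, with loss of the C2 configuration. The prenyl alkene of A3 can itself add to the ketene. A1 carries two kinds of protecting group, one of them acid-labile, so an acidic deprotection beside the prenyl group is needed.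
- On step economy the alternative is clearly longer, since both partners need several steps. On security of the stereocentre it is better before the key step and worse during it.

**Alternative 2:** C2–C3 is cut. The precursor is the racemic cyclic enol acetal A5, in which C2 is an acetal carbon between O1 and the oxygen of an exocyclic enol ether at the future C4. A confined chiral imidodiphosphorimidate acid would ionise the C2–O bond on the enol side; the stereocentre of A5 vanishes in the planar aryloxycarbenium ion, and the tethered enol attacks one face of that ion through its CH2 carbon under control of the chiral anion, closing ring C to A4. A4 is the same compound as 13.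
- In its favour: the ketone oxidation level is reached directly, saving the two steps after the key step (better). The C–C bond forms intramolecularly, so the prenyl alkene cannot compete and no styrene can oligomerise (better). The ring-B partner would be the aldehyde A6, which is more stable than a vinylphenol (better). Both enantiomers of a racemate converge, so no stoichiometric chirality is needed (equal).
- Against it here: A5 has to be made from the stage of 7 by oxidation of the formyl group, acetalisation with A6 and carbonyl methylenation with Cp2TiMe2. These three extra operations make the total count about the same (equal). The enol acetal is very sensitive to moisture, the ion pair can fall apart into its two carbonyl components, and the strong acid that drives the shift can reopen the product by the same oxocarbenium ion and erode the C2 configuration.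
- Mechanistically both plans ask a chiral anion to control a cation next to O1 and neither has precedent on this substrate class (equal in novelty). The alternative needs a specialised, very acidic catalyst; the chosen plan needs a commercial phosphoric acid but two redox steps.

**Alternative 3:** O1–C8a is cut. The precursor is the bromo diol A8, a 1,3-diol whose ring-B carbinol is the future C2 and whose other carbinol is attached to a brominated, fully substituted ring A. CuI with a phenanthroline ligand and Cs2CO3 would join the ring-B carbinol oxygen to the brominated carbon and give the trans chroman-4-ol A7.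
- In its favour: intramolecular copper-mediated aryl ether formation is routine chemistry (better than the chosen, unprecedented key step). The C2 configuration would be installed beforehand by a reliable asymmetric carbonyl reduction or aldol method, and it is retained because the C–O bond at the stereocentre is not touched (better). Only one hydroxyl can reach the bromide through a six-membered closure, so chemoselectivity is not in question (equal).
- Against it here: the brominated, prenylated ring-A building block is hard to make, because electrophilic bromination and a prenyl alkene do not coexist and the order of events adds steps. Two carbinol centres must be set although the C4 one is oxidised away; the chosen plan also sets and erases C4 (equal). An electron-rich aryl bromide and a secondary benzylic alkoxide are poor partners, so the coupling needs heat and carbonate base, under which the benzylic 1,3-diol can eliminate or fragment. The methoxymethyl ethers of A7 must finally be removed with acid beside the prenyl group and a labile stereocentre.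
- The key step is the most secure of the four, but the route is the longest and the least convergent, and its end-game is less safe than buffered fluoride.

Key step: step 5

Remark: which mirror-image form of the phosphoric acid leads to (2S) cannot be derived from first principles; the route is written for the form that gives this sense in a test reaction. The 2,4-cis adduct that leads to the (2S)-flavanone is (2S,4S).

## Route

Step 1
Reactants: 1 2,4,6-trihydroxybenzaldehyde
Product: 2 2,4-bis(tert-butyldimethylsilyloxy)-6-hydroxybenzaldehyde
Conditions: TBSCl (2.1 equiv), imidazole, DMF, 0 °C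
Reagents that add atoms: tert-butyldimethylsilyl chloride, CC(C)(C)[Si](C)(C)Cl
Why: Phenol silylation; the para hydroxyl and one ortho hydroxyl react, while the last ortho hydroxyl is hydrogen-bonded to the formyl oxygen and reacts much more slowly, as in the familiar bis-alkylations of this aldehyde, so limiting the silyl chloride should stop the reaction at the bis-ether.

Step 2
Reactants: 2 2,4-bis(tert-butyldimethylsilyloxy)-6-hydroxybenzaldehyde; 3 3-methylbut-2-en-1-ol
Product: 4 2,4-bis(tert-butyldimethylsilyloxy)-6-(3-methylbut-2-enyloxy)benzaldehyde
Conditions: PPh3, DIAD, THF, 0 °C to rt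
Reagents that add atoms: none
Why: Mitsunobu etherification; the chelated phenol is acidic enough to be alkylated at oxygen by the primary allylic alcohol under neutral conditions, which avoids the carbonate bases that cleave or scramble aryl silyl ethers.

Step 3
Reactants: 4 2,4-bis(tert-butyldimethylsilyloxy)-6-(3-methylbut-2-enyloxy)benzaldehyde
Product: 7 6-hydroxy-2,4-bis(tert-butyldimethylsilyloxy)-3-(3-methylbut-2-enyl)benzaldehyde, via ortho-dienone 5 (not isolated), via para-dienone 6 (not isolated)
Conditions: PhNEt2, 195 °C, sealed tube, Ar
Reagents that add atoms: none
Why: Aromatic para-Claisen (Claisen–Cope) rearrangement; a [3,3] shift to the free ortho carbon gives 5 with a reverse-prenyl group, a second [3,3] shift carries the unit, re-inverted, to the para carbon between the two silyloxy groups (6), and enolisation gives 7. This tandem shift is the standard entry to 6-prenyl rather than 8-prenyl flavonoid building blocks from 2-prenyloxy-4,6-dialkoxyaryl carbonyl compounds, and the one hydroxyl it releases is the one that becomes O1.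

Step 4
Reactants: 8 2-methoxy-4-vinylphenol
Product: 9 tert-butyl(4-ethenyl-2-methoxyphenoxy)dimethylsilane
Conditions: TBSCl, imidazole, CH2Cl2, 0 °C to rt
Reagents that add atoms: tert-butyldimethylsilyl chloride, CC(C)(C)[Si](C)(C)Cl
Why: Routine phenol silylation under mild base at low temperature, which the polymerisable styrene tolerates; the silyl ether keeps the para oxygen as a donor for the benzylic cation and protects ring B in the later oxidation.

Step 5
Reactants: 7 6-hydroxy-2,4-bis(tert-butyldimethylsilyloxy)-3-(3-methylbut-2-enyl)benzaldehyde; 9 tert-butyl(4-ethenyl-2-methoxyphenoxy)dimethylsilane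
Product: 11 (2S,4S)-5,7-bis(tert-butyldimethylsilyloxy)-2-[4-(tert-butyldimethylsilyloxy)-3-methoxyphenyl]-4-methoxy-6-(3-methylbut-2-enyl)chroman, via dimethyl acetal 10 (not isolated)
Conditions: HC(OMe)3 (1.5 equiv), 9 (2 equiv), 3,3'-bis(2,4,6-triisopropylphenyl)-1,1'-binaphthyl-2,2'-diyl hydrogen phosphate (10 mol %; the enantiomer that gives the (2S,4S) adduct), 4 Å MS, toluene, −20 to 0 °C; Et3N quench
Reagents that add atoms: trimethyl orthoformate, COC(OC)OC
Why: Proposed new method: the orthoformate turns 7 into acetal 10, from which the chiral acid expels methanol to give a methyl oxocarbenium ion (the O-protonated form of a 4-methoxy ortho-quinone methide) held by the phosphate through an ion pair and a hydrogen bond to the free phenolic OH; the CH2 terminus of 9 adds to the cationic carbon (C3–C4) and the para-silyloxybenzyl cation so formed is captured by the phenolic oxygen (O1–C2). The closest known reaction types are the acid-promoted annulation of salicylaldehyde acetals with styrenes to racemic cis-4-alkoxy-2-arylchromans and chiral phosphoric acid-catalysed [4+2] cycloadditions of ortho-quinone methides with styrenes; the new element is enantiocontrol over an aldehyde-derived heterodiene that carries its own oxygen at C4. Ring C is closed in the sense of an inverse-electron-demand hetero-Diels–Alder reaction; in the stepwise limit the closure is a 6-exo-trig capture of the benzylic cation by O1. C4 is set when 9 approaches the face of the ion-paired oxocarbenium that the 3,3'-aryl groups of the catalyst leave open, and C2 is set in the ring closure on that same face through a chair-like, endo arrangement with aryl and methoxy both pseudo-equatorial, so the cis relation ties (2S) to (4S). Regiochemistry follows from the polarity of the styrene, and since only one hydroxyl of 7 is free only the 6-prenyl chroman can form. Chemoselectivity over the prenyl double bond rests on the much higher nucleophilicity of the para-oxygenated styrene, used in excess, and on the two flanking silyl ethers, which shield the prenyl group and block its cyclisation. Toluene with a stoichiometric methoxy donor instead of bulk methanol keeps the ion pair tight and spares the silyl ethers that stand ortho and para to the cationic carbon. Low temperature and an amine quench limit re-ionisation of 11 at C4 or C2.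

Step 6
Reactants: 11 (2S,4S)-5,7-bis(tert-butyldimethylsilyloxy)-2-[4-(tert-butyldimethylsilyloxy)-3-methoxyphenyl]-4-methoxy-6-(3-methylbut-2-enyl)chroman
Product: 12 (2S)-5,7-bis(tert-butyldimethylsilyloxy)-2-[4-(tert-butyldimethylsilyloxy)-3-methoxyphenyl]-6-(3-methylbut-2-enyl)chroman-4-ol (both C4 epimers)
Conditions: PPTS (0.2 equiv), acetone/H2O (5:1), 0 °C to rt; NaHCO3 quench
Reagents that add atoms: water, O
Why: SN1 solvolysis of a benzylic methyl ether; C4 sits on a tri-oxygenated ring and ionises under very mild acid, and water in large excess captures the cation as the carbinol. Either C4 epimer is acceptable because C4 is oxidised next; the aryl silyl ethers, the flanked prenyl group and the far less ionisable C2–O1 bond should be untouched.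

Step 7
Reactants: 12 (2S)-5,7-bis(tert-butyldimethylsilyloxy)-2-[4-(tert-butyldimethylsilyloxy)-3-methoxyphenyl]-6-(3-methylbut-2-enyl)chroman-4-ol (both C4 epimers)
Product: 13 (2S)-5,7-bis(tert-butyldimethylsilyloxy)-2-[4-(tert-butyldimethylsilyloxy)-3-methoxyphenyl]-6-(3-methylbut-2-enyl)chroman-4-one
Conditions: activated MnO2 (excess), CH2Cl2, rt
Reagents that add atoms: none
Why: MnO2 oxidation of a benzylic alcohol under neutral, heterogeneous conditions; no acid is generated that could re-ionise C4, the prenyl alkene and silyl ethers are inert, both epimers converge on one ketone, and C2 is not involved.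

Step 8
Reactants: 13 (2S)-5,7-bis(tert-butyldimethylsilyloxy)-2-[4-(tert-butyldimethylsilyloxy)-3-methoxyphenyl]-6-(3-methylbut-2-enyl)chroman-4-one
Product: 14 (2S)-5,7-dihydroxy-2-(4-hydroxy-3-methoxyphenyl)-6-(3-methylbut-2-enyl)chroman-4-one
Conditions: Bu4NF/AcOH (1:1, 3.5 equiv), THF, 0 °C
Reagents that add atoms: none
Why: Fluoride cleavage of aryl silyl ethers; the acetic acid buffer keeps the released phenols protonated, so ring C does not open to the chalcone and (2S) is retained, and no acid strong enough to cyclise the prenyl group onto a neighbouring hydroxyl is present.

## Compound list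

1 | 2,4,6-trihydroxybenzaldehyde | O=Cc1c(O)cc(O)cc1O | starting material
2 | 2,4-bis(tert-butyldimethylsilyloxy)-6-hydroxybenzaldehyde | O=Cc1c(O)cc(O[Si](C)(C)C(C)(C)C)cc1O[Si](C)(C)C(C)(C)C | intermediate
3 | 3-methylbut-2-en-1-ol | CC(C)=CCO | starting material
4 | 2,4-bis(tert-butyldimethylsilyloxy)-6-(3-methylbut-2-enyloxy)benzaldehyde | O=Cc1c(OCC=C(C)C)cc(O[Si](C)(C)C(C)(C)C)cc1O[Si](C)(C)C(C)(C)C | intermediate
5 | 2,4-bis(tert-butyldimethylsilyloxy)-5-(2-methylbut-3-en-2-yl)-6-oxocyclohexa-1,3-diene-1-carbaldehyde (ortho-dienone; racemic; not isolated) | O=CC1=C(O[Si](C)(C)C(C)(C)C)C=C(O[Si](C)(C)C(C)(C)C)C(C(C)(C)C=C)C1=O | intermediate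
6 | 2,4-bis(tert-butyldimethylsilyloxy)-3-(3-methylbut-2-enyl)-6-oxocyclohexa-1,4-diene-1-carbaldehyde (para-dienone; racemic; not isolated) | O=CC1=C(O[Si](C)(C)C(C)(C)C)C(CC=C(C)C)C(O[Si](C)(C)C(C)(C)C)=CC1=O | intermediate
7 | 6-hydroxy-2,4-bis(tert-butyldimethylsilyloxy)-3-(3-methylbut-2-enyl)benzaldehyde | O=Cc1c(O)cc(O[Si](C)(C)C(C)(C)C)c(CC=C(C)C)c1O[Si](C)(C)C(C)(C)C | intermediate
8 | 2-methoxy-4-vinylphenol | C=Cc1ccc(O)c(OC)c1 | starting material
9 | tert-butyl(4-ethenyl-2-methoxyphenoxy)dimethylsilane | C=Cc1ccc(O[Si](C)(C)C(C)(C)C)c(OC)c1 | intermediate
10 | 2-(dimethoxymethyl)-3,5-bis(tert-butyldimethylsilyloxy)-4-(3-methylbut-2-enyl)phenol (dimethyl acetal of 7; not isolated) | COC(OC)c1c(O)cc(O[Si](C)(C)C(C)(C)C)c(CC=C(C)C)c1O[Si](C)(C)C(C)(C)C | intermediate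
11 | (2S,4S)-5,7-bis(tert-butyldimethylsilyloxy)-2-[4-(tert-butyldimethylsilyloxy)-3-methoxyphenyl]-4-methoxy-6-(3-methylbut-2-enyl)chroman | CC(C)(C)[Si](C)(C)Oc1ccc([C@@H]2C[C@H](OC)c3c(cc(O[Si](C)(C)C(C)(C)C)c(CC=C(C)C)c3O[Si](C)(C)C(C)(C)C)O2)cc1OC | intermediate
12 | (2S)-5,7-bis(tert-butyldimethylsilyloxy)-2-[4-(tert-butyldimethylsilyloxy)-3-methoxyphenyl]-6-(3-methylbut-2-enyl)chroman-4-ol (both C4 epimers) | CC(C)(C)[Si](C)(C)Oc1ccc([C@@H]2CC(O)c3c(cc(O[Si](C)(C)C(C)(C)C)c(CC=C(C)C)c3O[Si](C)(C)C(C)(C)C)O2)cc1OC | intermediate
13 | (2S)-5,7-bis(tert-butyldimethylsilyloxy)-2-[4-(tert-butyldimethylsilyloxy)-3-methoxyphenyl]-6-(3-methylbut-2-enyl)chroman-4-one | CC(C)(C)[Si](C)(C)Oc1ccc([C@@H]2CC(=O)c3c(cc(O[Si](C)(C)C(C)(C)C)c(CC=C(C)C)c3O[Si](C)(C)C(C)(C)C)O2)cc1OC | intermediate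
14 | (2S)-5,7-dihydroxy-2-(4-hydroxy-3-methoxyphenyl)-6-(3-methylbut-2-enyl)chroman-4-one | COc1cc([C@@H]2CC(=O)c3c(cc(O)c(CC=C(C)C)c3O)O2)ccc1O | target

## Step count and risks

Total step count: 8. Longest linear sequence: 7 steps (steps 1, 2, 3, 5, 6, 7, 8); step 4 is the one-step branch to 9.

**Step 5 (key step).** The most likely failure is poor facial discrimination. The styrene has no hydrogen-bond donor to anchor it to the catalyst, so only the shape of the catalyst pocket distinguishes the two faces of the oxocarbenium ion. Secondary failures are Friedel–Crafts oligomerisation of the electron-rich rings on the cation and loss of the silyl group ortho to the cationic carbon.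
Fallback (known chemistry, from 7 and 9, rejoining at 13): the same three-component annulation is run with an achiral acid (diphenyl hydrogen phosphate, or catalytic TMSOTf if more acidity is needed) and trimethyl orthoformate. This should give the racemic cis-4-methoxy-2-arylchroman F1. Hydrolysis and MnO2 oxidation as in steps 6 and 7 should give the racemic chroman-4-ol F2 and the racemic chroman-4-one F3. F3 is then resolved kinetically by asymmetric transfer hydrogenation with RuCl[(S,S)-TsDPEN](p-cymene) or its mirror image in HCO2H/Et3N, a known resolution of flavanones. The antipode of the complex is chosen so that the (2R) ketone is reduced to the cis (2R,4R)-chroman-4-ol F4 and (2S)-13 is left behind. Half of the material is the ceiling.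

**Step 3.** The ortho-dienone may enolise before the second shift, leaving a reverse-prenyl group at the ortho carbon. The formyl group may also react with the neighbouring prenyl ether in a thermal carbonyl-ene process, and the silyl groups may migrate at 195 °C.
Fallback (from 3, rejoining at 7): the prenyl group is placed before the formyl group on a symmetrical ring. 3 alkylates commercial phloroglucinol (in excess) under BF3·OEt2 in dioxane to give 2-(3-methylbut-2-enyl)benzene-1,3,5-triol F5. Exhaustive silylation (TBSCl, imidazole) gives 1,3,5-tris(tert-butyldimethylsilyloxy)-2-(3-methylbut-2-enyl)benzene F6. The one silyl ether without an ortho substituent is removed with K2CO3 (1 equiv) in MeOH at low temperature to give 3,5-bis(tert-butyldimethylsilyloxy)-4-(3-methylbut-2-enyl)phenol F7; this selectivity is sterically reasoned and is the weak point of the fallback. MgCl2/Et3N/paraformaldehyde ortho-formylation, at either of the two equivalent positions, gives 7.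

**Step 6.** The C4 cation may lose a proton from C3 (elimination to the flav-3-ene) or be attacked by the unsubstituted C8 of another molecule, the process that turns flavan-4-ols into oligomers. The silyl group at O5 may also be lost through the silyloxy-carbenium form.
Fallback (from 11, rejoining at 13): the ionisation is avoided by an oxidative route. DDQ in CH2Cl2/pH 7 buffer at 0 °C abstracts hydride from C4, whose axial C–H in the cis isomer is aligned with the tri-oxygenated ring, and the resulting oxocarbenium ion is hydrolysed through the hemiketal to the ketone. This makes no new compound (F0) and saves a step. The risk is competing hydride abstraction at the prenyl CH2 or at C2.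

**Step 2.** Etherification of a hindered, hydrogen-bonded phenol may stall, or allylic transposition may give the reverse-prenyl ether.
Fallback (from 2, rejoining at 4): silver-assisted O-alkylation with prenyl bromide and Ag2O in CH2Cl2. The electrophile is activated without a soluble phenoxide, so the silyl ethers are not scrambled. No new compound is made (F0).

## Further compounds

F1 | step 5 | racemic cis-(2RS,4RS)-5,7-bis(tert-butyldimethylsilyloxy)-2-[4-(tert-butyldimethylsilyloxy)-3-methoxyphenyl]-4-methoxy-6-(3-methylbut-2-enyl)chroman | CC(C)(C)[Si](C)(C)Oc1ccc(C2CC(OC)c3c(cc(O[Si](C)(C)C(C)(C)C)c(CC=C(C)C)c3O[Si](C)(C)C(C)(C)C)O2)cc1OC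
F2 | step 5 | racemic 5,7-bis(tert-butyldimethylsilyloxy)-2-[4-(tert-butyldimethylsilyloxy)-3-methoxyphenyl]-6-(3-methylbut-2-enyl)chroman-4-ol (C4 epimers) | CC(C)(C)[Si](C)(C)Oc1ccc(C2CC(O)c3c(cc(O[Si](C)(C)C(C)(C)C)c(CC=C(C)C)c3O[Si](C)(C)C(C)(C)C)O2)cc1OC
F3 | step 5 | racemic 5,7-bis(tert-butyldimethylsilyloxy)-2-[4-(tert-butyldimethylsilyloxy)-3-methoxyphenyl]-6-(3-methylbut-2-enyl)chroman-4-one | CC(C)(C)[Si](C)(C)Oc1ccc(C2CC(=O)c3c(cc(O[Si](C)(C)C(C)(C)C)c(CC=C(C)C)c3O[Si](C)(C)C(C)(C)C)O2)cc1OC
F4 | step 5 | (2R,4R)-5,7-bis(tert-butyldimethylsilyloxy)-2-[4-(tert-butyldimethylsilyloxy)-3-methoxyphenyl]-6-(3-methylbut-2-enyl)chroman-4-ol | CC(C)(C)[Si](C)(C)Oc1ccc([C@H]2C[C@@H](O)c3c(cc(O[Si](C)(C)C(C)(C)C)c(CC=C(C)C)c3O[Si](C)(C)C(C)(C)C)O2)cc1OC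
F5 | step 3 | 2-(3-methylbut-2-enyl)benzene-1,3,5-triol | CC(C)=CCc1c(O)cc(O)cc1O
F6 | step 3 | 1,3,5-tris(tert-butyldimethylsilyloxy)-2-(3-methylbut-2-enyl)benzene | CC(C)=CCc1c(O[Si](C)(C)C(C)(C)C)cc(O[Si](C)(C)C(C)(C)C)cc1O[Si](C)(C)C(C)(C)C
F7 | step 3 | 3,5-bis(tert-butyldimethylsilyloxy)-4-(3-methylbut-2-enyl)phenol | CC(C)=CCc1c(O[Si](C)(C)C(C)(C)C)cc(O)cc1O[Si](C)(C)C(C)(C)C
F0 | step 6 | none | none
F0 | step 2 | none | none
A1 | alternative 1 | (2S)-5-hydroxy-2-[3-methoxy-4-(methoxymethoxy)phenyl]-6-(3-methylbut-2-enyl)-7-(triisopropylsilyloxy)chroman-4-one | COCOc1ccc([C@@H]2CC(=O)c3c(cc(O[Si](C(C)C)(C(C)C)C(C)C)c(CC=C(C)C)c3O)O2)cc1OC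
A2 | alternative 1 | (2S)-6-(2-diazoacetyl)-2-[3-methoxy-4-(methoxymethoxy)phenyl]-2,3-dihydro-4H-pyran-4-one | COCOc1ccc([C@@H]2CC(=O)C=C(C(=O)C=[N+]=[N-])O2)cc1OC
A3 | alternative 1 | triisopropyl[(5-methylhex-4-en-1-yn-1-yl)oxy]silane | CC(C)=CCC#CO[Si](C(C)C)(C(C)C)C(C)C
A4 | alternative 2 | (2S)-5,7-bis(tert-butyldimethylsilyloxy)-2-[4-(tert-butyldimethylsilyloxy)-3-methoxyphenyl]-6-(3-methylbut-2-enyl)chroman-4-one | CC(C)(C)[Si](C)(C)Oc1ccc([C@@H]2CC(=O)c3c(cc(O[Si](C)(C)C(C)(C)C)c(CC=C(C)C)c3O[Si](C)(C)C(C)(C)C)O2)cc1OC
A5 | alternative 2 | racemic 5,7-bis(tert-butyldimethylsilyloxy)-2-[4-(tert-butyldimethylsilyloxy)-3-methoxyphenyl]-4-methylidene-6-(3-methylbut-2-enyl)-4H-1,3-benzodioxine | C=C1OC(c2ccc(O[Si](C)(C)C(C)(C)C)c(OC)c2)Oc2cc(O[Si](C)(C)C(C)(C)C)c(CC=C(C)C)c(O[Si](C)(C)C(C)(C)C)c21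
A6 | alternative 2 | 4-(tert-butyldimethylsilyloxy)-3-methoxybenzaldehyde | CC(C)(C)[Si](C)(C)Oc1ccc(C=O)cc1OC
A7 | alternative 3 | (2S,4R)-5,7-bis(methoxymethoxy)-2-[3-methoxy-4-(methoxymethoxy)phenyl]-6-(3-methylbut-2-enyl)chroman-4-ol | COCOc1ccc([C@@H]2C[C@@H](O)c3c(cc(OCOC)c(CC=C(C)C)c3OCOC)O2)cc1OC
A8 | alternative 3 | (1S,3R)-3-[6-bromo-2,4-bis(methoxymethoxy)-3-(3-methylbut-2-enyl)phenyl]-1-[3-methoxy-4-(methoxymethoxy)phenyl]propane-1,3-diol | COCOc1ccc([C@@H](O)C[C@@H](O)c2c(Br)cc(OCOC)c(CC=C(C)C)c2OCOC)cc1OC
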